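(All runs are calculated with made-up constants, noise included.)

Late times in the gamma run are read here for a fraction, not a rate. From 3.00 h to 6.00 h the gamma target grows by a factor of 1.69, less than 2, so the readings bend. With a scatter of 2 percentage points, no final level is taken from these points. What is read instead is how the target in the gamma run stands to the target in the eta run.

all flasks: starting material 0.085 M
- gamma: first nucleophile 0.051 M; second nucleophile 0.0044 M; protic impurity 0.085 M; run made earlier
- eta: first nucleophile 0.051 M; second nucleophile 0.033 M; protic impurity 0.085 M; run made earlier
- epsilon: first nucleophile 0.051 M; second nucleophile 0.33 M; protic impurity 0.085 M; run made earlier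
- maple: first nucleophile 0.0510 M; second nucleophile 0.00400 M; protic impurity 0.0850 M; time 15 h
- cedar: first nucleophile 0.0510 M; second nucleophile 0.0120 M; protic impurity 0.0850 M; time 15 h
- birch: first nucleophile 0.0510 M; second nucleophile 0.0300 M; protic impurity 0.0850 M; time 15 h
- ash: first nucleophile 0.0510 M; second nucleophile 0.100 M; protic impurity 0.0850 M; time 15 h
- elm: first nucleophile 0.0510 M; second nucleophile 0.300 M; protic impurity 0.0850 M; time 15 h

- gamma (time / h: target / %): 1.50: 9; 3.00: 13; 5.00: 21; 6.00: 22; 8.00: 27
- eta (time / h: target / %): 1.50: 6; 3.00: 6; 5.00: 16; 6.00: 11; 8.00: 15
- epsilon (time / h: target / %): 0.667: 0; 1.00: 3; 2.00: 1; 4.00: 3; 8.00: 6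

(standard deviation of a reading: 2 percentage points)

- the numbers in the tables scatter with a standard deviation of 2 percentage points
- "hardly changes" means that all values lie within two and a half points (for a concentration: within two and a half percent of the largest)

- amount of target at the end, in percent of the starting material charged for maple, cedar, birch, ash, elm, in this order
- the shape of the row from first to last (hardly changes / rises all the way / falls all the way / falls, then rises / rises, then falls)

My own reckoning follows one molecule. Suppose it reaches an intermediate that meets either first nucleophile, giving target, or second nucleophile, giving something else. At a fixed charge of first nucleophile, the chance of target is then K/(K+c), where c is the charge of second nucleophile. If second nucleophile acts at this fork and nowhere earlier, gamma and eta share one time course, and their ratio at any common time is (K+c of eta)/(K+c of gamma).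

The summed readings at the common times give a gamma-to-eta ratio of 1.70, and so a reading of K = 0.0362 M. This is the half-capture concentration, a selectivity factor written as a concentration: at c = K the chance is half. Carried to epsilon at 8.00 h, it gives 3.00% against a reading of 6%.

Drawn against c, the row starts nearly flat, with maple at 0.901 of the undivided level. Its knee lies at K, above birch and below ash. Ash stands at 0.266 of that level and elm at 0.108. The row therefore falls throughout, and elm over maple is 0.120.

The forecast gives 35%, 30%, 23%, 14% and 9%, a row that falls all the way, and holds that second nucleophile “acts as a competitor or inhibitor”. It agrees with my reckoning on the shape, but its elm over maple, 0.257, is larger than mine.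

The flask gives 24.2%, 21.0%, 16.3%, 8.65% and 3.70%, a row that falls all the way, with elm over maple at 0.153.

    first nucleophile + intermediate → target (k = 22.3 M⁻¹ min⁻¹)
    second nucleophile + intermediate → other capture product (k = 23.0 M⁻¹ min⁻¹)
    starting material + protic impurity → quenched substrate (k = 0.106 M⁻¹ min⁻¹)
    starting material → intermediate (k = 0.00180 min⁻¹)

In maple at 1.14 h, starting material passes into quenched substrate 3.2 times as fast as into intermediate, and still 1.4 times as fast at 15.0 h, leaving 72.9% quenched and 26.1% in the two capture products. In ash, the K read from gamma and eta gives, as K/c with the charge of second nucleophile, a ratio of target to other capture product of 0.362, and the ash flask holds 0.496.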